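**Plan**

- Retrosynthesis: the acetate and a TBS helper on the C4 oxygen are removed first. One operation then cuts both the OCH2–CH= bond (C1–C2 of the octadienyl chain) and the C3–CH3 bond, giving a terminal alkyne, trimethylaluminium and 4-(chloromethoxy)-5-methylcoumarin.
- Enabling feature: the chain atoms C3(CH3)=C2H–C1H2–O4 (O4 being the exocyclic oxygen on C4 of the 2H-chromen-2-one ring) form an (E)-3-methylalk-2-enyl ether. This is what syn-methylmetalation of a C≡C–H terminus followed by capture with an α-chloro ether delivers, and the oxygen on C1 is what makes C1 such an electrophile.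
- Forward order: the pyranone ring of the coumarin is closed first from 2'-hydroxy-6'-methylacetophenone and then O-chloromethylated. The chain is built from 4-methylpent-3-enoic acid as Weinreb amide, silyl ynone, R carbinol, silyl ether and terminal alkyne. The three components are joined in step 8, and desilylation and acetylation finish the route.
- Stereochemistry: C4 (R) comes from Ru/(R,R)-TsDPEN transfer hydrogenation of the ynone. The 2E alkene comes from the syn carbometalation and the retentive C–C coupling.

Key step: step 8

Assumption: 2'-hydroxy-6'-methylacetophenone and 4-methylpent-3-enoic acid are taken as catalogue chemicals; chloromethyl ether 3 is moisture-sensitive and is used directly after it is made.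

**Route**

Step 1
Reactants: 1 2'-hydroxy-6'-methylacetophenone
Product: 2 4-hydroxy-5-methyl-2H-chromen-2-one
Conditions: NaH (3 equiv), (EtO)2CO, toluene, 110 °C; then aq. HCl
Reagents that add atoms: diethyl carbonate, CCOC(=O)OCC
Why: Claisen condensation of the ketone enolate with the carbonate followed by lactonisation onto the phenol oxygen is the standard 4-hydroxycoumarin synthesis, and the 6'-methyl group ends up at C5.

Step 2
Reactants: 2 4-hydroxy-5-methyl-2H-chromen-2-one
Product: 3 4-(chloromethoxy)-5-methyl-2H-chromen-2-one
Conditions: ClCH2OSO2Cl (1.5 equiv), NaHCO3, n-Bu4NHSO4 (10 mol%), CH2Cl2/H2O, 0 °C → rt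
Reagents that add atoms: chloromethyl chlorosulfate, ClCOS(=O)(=O)Cl
Why: The 4-hydroxycoumarin anion is a vinylogous carboxylate and should be alkylated on O4 by this hard electrophile, with chlorosulfate leaving in preference to chloride, as in chloromethyl ester formation from carboxylic acids (phase-transfer O-chloromethylation).

Step 3
Reactants: 4 4-methylpent-3-enoic acid
Product: 5 N-methoxy-N,4-dimethylpent-3-enamide
Conditions: MeNHOMe·HCl, EDC·HCl, HOBt, N-methylmorpholine, CH2Cl2, 0 °C → rt
Reagents that add atoms: N,O-dimethylhydroxylamine hydrochloride, Cl.CNOC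
Why: Carbodiimide amidation gives the Weinreb amide, and the DMAP-free conditions should keep the β,γ-alkene from moving into conjugation.

Step 4
Reactants: 5 N-methoxy-N,4-dimethylpent-3-enamide, 6 (trimethylsilyl)acetylene
Product: 8 6-methyl-1-(trimethylsilyl)hept-5-en-1-yn-3-one, via lithium (trimethylsilyl)acetylide 7 (not isolated)
Conditions: 6, n-BuLi, THF, –78 °C; then 5, –78 → 0 °C; cold aq. NH4Cl
Reagents that add atoms: none
Why: In this Weinreb ketone synthesis the chelated tetrahedral intermediate should stop the reaction at the ynone, and the acetylide is too weak a base to enolise the allylic CH2.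

Step 5
Reactants: 8 6-methyl-1-(trimethylsilyl)hept-5-en-1-yn-3-one
Product: 9 (3R)-6-methyl-1-(trimethylsilyl)hept-5-en-1-yn-3-ol
Conditions: Ru[(R,R)-TsDPEN](p-cymene) (1 mol%), i-PrOH, rt
Reagents that add atoms: none
Why: In this Noyori asymmetric transfer hydrogenation the (R,R) ligand, with the alkynyl group acting as the π-substituent, should deliver hydride to the face that gives the R carbinol, and the base-free Ru–H/N–H catalyst reduces only the C=O group.

Step 6
Reactants: 9 (3R)-6-methyl-1-(trimethylsilyl)hept-5-en-1-yn-3-ol
Product: 10 tert-butyl(dimethyl){[(3R)-6-methyl-1-(trimethylsilyl)hept-5-en-1-yn-3-yl]oxy}silane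
Conditions: TBSCl, imidazole, DMF, rt
Reagents that add atoms: tert-butyldimethylsilyl chloride, CC(C)(C)[Si](C)(C)Cl
Why: Standard silylation of a secondary alcohol masks the oxygen for the organoaluminium step and does not touch the stereocentre.

Step 7
Reactants: 10 tert-butyl(dimethyl){[(3R)-6-methyl-1-(trimethylsilyl)hept-5-en-1-yn-3-yl]oxy}silane
Product: 11 tert-butyl(dimethyl){[(3R)-6-methylhept-5-en-1-yn-3-yl]oxy}silane
Conditions: K2CO3 (cat.), MeOH, rt
Reagents that add atoms: none
Why: Methanolysis cleaves the alkynyl C–Si bond selectively (protodesilylation), while the O–TBS ether is stable to these conditions.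

Step 8
Reactants: 11 tert-butyl(dimethyl){[(3R)-6-methylhept-5-en-1-yn-3-yl]oxy}silane, 12 trimethylaluminium, 3 4-(chloromethoxy)-5-methyl-2H-chromen-2-one
Product: 15 4-{[(2E,4R)-4-[(tert-butyldimethylsilyl)oxy]-3,7-dimethylocta-2,6-dien-1-yl]oxy}-5-methyl-2H-chromen-2-one, via alkenyldimethylalane 13 (not isolated), via lithium alkenylalanate 14 (not isolated)
Conditions: AlMe3 (2 equiv), Cp2ZrCl2 (20 mol%), CH2Cl2, 0 °C → rt; evaporate volatiles and excess AlMe3, extract into hexane; n-BuLi (1 equiv), 0 °C; then 3, THF, –78 → 0 °C
Reagents that add atoms: none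
Why: Cp2ZrCl2/AlMe3 adds Me–Al syn across the terminal C≡C (Negishi zirconium-catalysed methylalumination), methyl to the internal carbon and aluminium to the terminus, so alane 13 already carries the C3 methyl group and the E geometry; n-BuLi then turns 13 into the nucleophilic alanate 14, whose alkenyl group displaces chloride from the O–CH2–Cl carbon of 3 (SN2) with retention at the sp2 carbon. The closest known reaction type is the one-pot carboalumination, ate formation and alkylation of terminal alkynes with chloromethyl alkyl ethers, the established entry to (E)-3-methylalk-2-enyl ethers. No ring is closed and no stereocentre is created: the C2=C3 geometry follows from the syn addition (CH3 and Al cis, hence the carbinol carbon and the new CH2O carbon trans), and the R centre at C4 from step 5 is not involved. The step needs regioselectivity in the carbometalation, which the terminal alkyne and the branched α-silyloxy carbon should secure (aluminium on the unhindered terminus, so no β-alkoxy elimination is possible). It also needs chemoselectivity, which rests on the inertness of the trisubstituted C6=C7 alkene and the silyl ether towards Zr/Al and on the much higher SN2 reactivity of the α-chloro ether carbon than of the lactone C2 or the enol ether C4 towards the alanate at –78 °C. Transfer of the alkenyl group in preference to methyl or butyl is the normal behaviour of alkenyl(trialkyl)alanates.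

Step 9
Reactants: 15 4-{[(2E,4R)-4-[(tert-butyldimethylsilyl)oxy]-3,7-dimethylocta-2,6-dien-1-yl]oxy}-5-methyl-2H-chromen-2-one
Product: 16 4-{[(2E,4R)-4-hydroxy-3,7-dimethylocta-2,6-dien-1-yl]oxy}-5-methyl-2H-chromen-2-one
Conditions: TBAF, AcOH (1:1), THF, 0 °C → rt
Reagents that add atoms: none
Why: Buffered fluoride desilylation should free the allylic alcohol without attack on the lactone or the C4 enol ether and without ionising the allylic aryl ether.

Step 10
Reactants: 16 4-{[(2E,4R)-4-hydroxy-3,7-dimethylocta-2,6-dien-1-yl]oxy}-5-methyl-2H-chromen-2-one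
Product: 17 (2E,4R)-3,7-dimethyl-1-[(5-methyl-2-oxo-2H-chromen-4-yl)oxy]octa-2,6-dien-4-yl acetate
Conditions: Ac2O, Et3N, DMAP (cat.), CH2Cl2, 0 °C → rt
Reagents that add atoms: acetic anhydride, CC(=O)OC(C)=O
Why: DMAP-catalysed acylation of the secondary allylic alcohol occurs at oxygen with retention, so the R configuration is carried into the target.

**Compound list**

1 | 2'-hydroxy-6'-methylacetophenone | CC(=O)c1c(C)cccc1O | starting material
2 | 4-hydroxy-5-methyl-2H-chromen-2-one | Cc1cccc2oc(=O)cc(O)c12 | intermediate
3 | 4-(chloromethoxy)-5-methyl-2H-chromen-2-one | Cc1cccc2oc(=O)cc(OCCl)c12 | intermediate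
4 | 4-methylpent-3-enoic acid | CC(C)=CCC(=O)O | starting material
5 | N-methoxy-N,4-dimethylpent-3-enamide | CON(C)C(=O)CC=C(C)C | intermediate
6 | (trimethylsilyl)acetylene | C#C[Si](C)(C)C | starting material
7 | lithium (trimethylsilyl)acetylide | [Li]C#C[Si](C)(C)C | intermediate
8 | 6-methyl-1-(trimethylsilyl)hept-5-en-1-yn-3-one | CC(C)=CCC(=O)C#C[Si](C)(C)C | intermediate
9 | (3R)-6-methyl-1-(trimethylsilyl)hept-5-en-1-yn-3-ol | C[Si](C)(C)C#C[C@H](O)CC=C(C)C | intermediate
10 | tert-butyl(dimethyl){[(3R)-6-methyl-1-(trimethylsilyl)hept-5-en-1-yn-3-yl]oxy}silane | CC(C)(C)[Si](C)(C)O[C@H](CC=C(C)C)C#C[Si](C)(C)C | intermediate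
11 | tert-butyl(dimethyl){[(3R)-6-methylhept-5-en-1-yn-3-yl]oxy}silane | CC(C)(C)[Si](C)(C)O[C@H](CC=C(C)C)C#C | intermediate
12 | trimethylaluminium | C[Al](C)C | starting material
13 | {(1E,3R)-3-[(tert-butyldimethylsilyl)oxy]-2,6-dimethylhepta-1,5-dien-1-yl}dimethylalane | CC(C)(C)[Si](C)(C)O[C@H](CC=C(C)C)/C(C)=C/[Al](C)C | intermediate
14 | lithium butyl{(1E,3R)-3-[(tert-butyldimethylsilyl)oxy]-2,6-dimethylhepta-1,5-dien-1-yl}dimethylalanate | CC(C)(C)[Si](C)(C)O[C@H](CC=C(C)C)/C(C)=C/[Al-](C)(C)CCCC.[Li+] | intermediate
15 | 4-{[(2E,4R)-4-[(tert-butyldimethylsilyl)oxy]-3,7-dimethylocta-2,6-dien-1-yl]oxy}-5-methyl-2H-chromen-2-one | CC(C)(C)[Si](C)(C)O[C@H](CC=C(C)C)/C(C)=C/COc1cc(=O)oc2cccc(C)c12 | intermediate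
16 | 4-{[(2E,4R)-4-hydroxy-3,7-dimethylocta-2,6-dien-1-yl]oxy}-5-methyl-2H-chromen-2-one | O[C@H](CC=C(C)C)/C(C)=C/COc1cc(=O)oc2cccc(C)c12 | intermediate
17 | (2E,4R)-3,7-dimethyl-1-[(5-methyl-2-oxo-2H-chromen-4-yl)oxy]octa-2,6-dien-4-yl acetate | CC(=O)O[C@H](CC=C(C)C)/C(C)=C/COc1cc(=O)oc2cccc(C)c12 | target

**Step count**

Total steps: 10. Longest linear sequence: 8 (steps 3 to 10, from 4-methylpent-3-enoic acid).

**Steps most likely to fail**

Step 8. The alanate may attack the lactone carbonyl or add to C4 with loss of the chloromethoxy group instead of displacing chloride. Methyl or butyl may be transferred in place of the alkenyl group, or the chloromethyl ether may be consumed by residual AlMe3. Fallback: setting out from 11, the same carboalumination and ate formation (through 13 and 14) followed by trapping with paraformaldehyde in THF should give (2E,4R)-4-[(tert-butyldimethylsilyl)oxy]-3,7-dimethylocta-2,6-dien-1-ol F1. Mitsunobu etherification of this alcohol with 2 (PPh3, DIAD, THF, 0 °C → rt) should then form the O4–C1 bond and return to the route at 15.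

Step 2. Alkylation may occur at C3 or at the lactone oxygen instead of O4. A second coumarin anion may displace chloride to give the methylene bis-ether, and the product may hydrolyse in the aqueous phase. Fallback: setting out from 2, O-alkylation with chloromethyl methyl sulfide (NaH, NaI, DMF, 0 °C → rt) should give 5-methyl-4-[(methylsulfanyl)methoxy]-2H-chromen-2-one F2. Chlorinolysis of this O,S-acetal with sulfuryl chloride (CH2Cl2, –78 → 0 °C, volatiles removed in vacuo) should give 3 under anhydrous conditions, where the route is rejoined.

Step 5. The skipped alkene may migrate into conjugation with the ketone before reduction, and facial selectivity may be insufficient for this ynone. Fallback: setting out from 5, DIBAL-H reduction (THF, –78 °C) should give 4-methylpent-3-enal F3, used crude. A zinc-mediated catalytic enantioselective alkynylation with 6 (Me2Zn, ProPhenol-type dinuclear zinc catalyst in the enantiomeric form that delivers the R carbinol, toluene, 0 °C) should then set C4 by C–C bond formation and return to the route at 9.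

**Further compounds**

F1 | step 8 | (2E,4R)-4-[(tert-butyldimethylsilyl)oxy]-3,7-dimethylocta-2,6-dien-1-ol | CC(C)(C)[Si](C)(C)O[C@H](CC=C(C)C)/C(C)=C/CO
F2 | step 2 | 5-methyl-4-[(methylsulfanyl)methoxy]-2H-chromen-2-one | Cc1cccc2oc(=O)cc(OCSC)c12
F3 | step 5 | 4-methylpent-3-enal | CC(C)=CCC=O
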